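## Retrosynthetic overview
1. The 7-O-prenyl bond is made last but one, on a flavone whose 5-OH and 4'-OH are masked as acetates. That diacetate comes from the triacetate of 5,7,4'-trihydroxy-3,8,3'-trimethoxyflavone by selective loss of the 7-acetate.
2. The triol comes from the 7,4'-di-O-benzyl-3,5,8,3'-tetra-O-methyl compound by hydrogenolysis and chelation-controlled 5-O-demethylation. The 3-OMe comes from C3 oxygenation of the flavone followed by O-methylation.
3. Ring C is the only ring that is built, by oxidative O1–C2 closure of a 2'-hydroxychalcone. Rings A and B are bought as benzenoid compounds.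
4. The key C–C disconnection is the chalcone Cα=Cβ bond. It is made by Claisen–Schmidt aldol condensation of 4-benzyloxy-2-hydroxy-3,6-dimethoxyacetophenone (ring A) with O-benzylvanillin (ring B).
5. The ring A ketone comes from symmetric 1,3-bis(benzyloxy)-2,5-dimethoxybenzene by acylation and ortho-debenzylation. That arene comes from 2,4,6-trihydroxybenzaldehyde, with a Baeyer–Villiger oxidation installing the future 8-oxygen.

Assumption: the target SMILES has no stereocentre and no stereogenic double bond, so the compound is achiral and no asymmetric step is needed. Transient stereocentres are racemic and are erased.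

## Route

Step 1
Reactants: 1 2,4,6-trihydroxybenzaldehyde
Product: 2 2,6-dihydroxy-4-methoxybenzaldehyde
Conditions: Me2SO4 (1.0 equiv), K2CO3 (1.0 equiv), acetone, reflux, 4 h
Reagents that add atoms: dimethyl sulfate, COS(=O)(=O)OC
Why: Williamson ether synthesis in which both ortho hydroxyls are hydrogen-bonded to the formyl oxygen, so one equivalent of base and electrophile methylates the free, most acidic 4-OH; no stereocentre is formed.

Step 2
Reactants: 2 2,6-dihydroxy-4-methoxybenzaldehyde
Product: 3 2,6-bis(benzyloxy)-4-methoxybenzaldehyde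
Conditions: BnBr (2.5 equiv), K2CO3 (3 equiv), DMF, 70 °C, 12 h
Reagents that add atoms: benzyl bromide, BrCc1ccccc1
Why: Williamson ether synthesis with excess halide in warm DMF overcomes the chelation of both remaining phenols and gives a mirror-symmetric dibenzyl ether.

Step 3
Reactants: 3 2,6-bis(benzyloxy)-4-methoxybenzaldehyde
Product: 5 2,6-bis(benzyloxy)-4-methoxyphenol, via aryl formate 4 (not isolated)
Conditions: mCPBA (1.3 equiv), CH2Cl2, 0 °C → rt; crude formate, then K2CO3 (0.1 equiv), MeOH, rt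
Reagents that add atoms: 3-chloroperoxybenzoic acid, O=C(OO)c1cccc(Cl)c1
Why: Baeyer–Villiger (Dakin-type) oxidation in which the very electron-rich aryl group migrates in preference to hydride, and mild methanolysis of the formate frees the phenol oxygen that becomes the 8-oxygen.

Step 4
Reactants: 5 2,6-bis(benzyloxy)-4-methoxyphenol
Product: 6 1,3-bis(benzyloxy)-2,5-dimethoxybenzene
Conditions: MeI (1.5 equiv), K2CO3 (2 equiv), DMF, rt
Reagents that add atoms: iodomethane, CI
Why: Williamson ether synthesis fixes the future 8-OMe and gives an arene whose two free ring positions are equivalent by symmetry.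

Step 5
Reactants: 6 1,3-bis(benzyloxy)-2,5-dimethoxybenzene
Product: 7 1-[2,4-bis(benzyloxy)-3,6-dimethoxyphenyl]ethan-1-one
Conditions: AcOH (3 equiv) premixed with (CF3CO)2O (1.5 equiv), CH2Cl2, 0 °C → rt
Reagents that add atoms: acetic acid, CC(=O)O
Why: Friedel–Crafts acylation by the mixed anhydride needs no Lewis acid on this phloroglucinol-type arene, so the benzyl ethers survive, symmetry allows only one regioisomer, and the first acyl group blocks a second acylation.

Step 6
Reactants: 7 1-[2,4-bis(benzyloxy)-3,6-dimethoxyphenyl]ethan-1-one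
Product: 8 1-[4-(benzyloxy)-2-hydroxy-3,6-dimethoxyphenyl]ethan-1-one
Conditions: MgBr2·OEt2 (2 equiv), toluene–Et2O 7:1, 75 °C; 1 M HCl work-up
Reagents that add atoms: none
Why: Chelation-controlled ether cleavage in which magnesium bridges the carbonyl and the crowded 2-benzyloxy oxygen and bromide removes that benzyl group, while the non-chelating 4-OBn and the far less labile 6-OMe remain, so the free OH sits next to the 3-OMe.

Step 7
Reactants: 9 vanillin (4-hydroxy-3-methoxybenzaldehyde)
Product: 10 4-(benzyloxy)-3-methoxybenzaldehyde (O-benzylvanillin)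
Conditions: BnBr (1.1 equiv), K2CO3 (1.5 equiv), DMF, 50 °C
Reagents that add atoms: benzyl bromide, BrCc1ccccc1
Why: Williamson ether synthesis removes the acidic phenol, which as its phenoxide would deactivate the aldehyde in the aldol step.

Step 8
Reactants: 8 1-[4-(benzyloxy)-2-hydroxy-3,6-dimethoxyphenyl]ethan-1-one + 10 4-(benzyloxy)-3-methoxybenzaldehyde
Product: 12 (E)-1-[4-(benzyloxy)-2-hydroxy-3,6-dimethoxyphenyl]-3-[4-(benzyloxy)-3-methoxyphenyl]prop-2-en-1-one, via aldol adduct 11 (not isolated)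
Conditions: KOH (50% aq, 10 equiv), EtOH, rt, 36–48 h; cold 2 M HCl to pH 4
Reagents that add atoms: none
Why: Claisen–Schmidt crossed aldol condensation in which only 8 can enolise and only 10 is a good acceptor, and E1cB loss of water from racemic 11 erases the carbinol stereocentre and gives the conjugated E-chalcone.

Step 9
Reactants: 12 (E)-chalcone
Product: 14 7-(benzyloxy)-2-[4-(benzyloxy)-3-methoxyphenyl]-5,8-dimethoxy-4H-chromen-4-one, via flavanone 13 (not isolated)
Conditions: I2 (0.1 equiv), DMSO, 130 °C, 3 h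
Reagents that add atoms: none
Why: Iodine-catalysed oxidative cyclisation in which oxa-Michael addition of the only free ortho hydroxyl (the other ortho oxygen is a methyl ether) gives racemic 13, and α-iodination with loss of HI, with DMSO as terminal oxidant, removes its stereocentre and closes ring C with 8-OMe regiochemistry.

Step 10
Reactants: 14 7-(benzyloxy)-2-[4-(benzyloxy)-3-methoxyphenyl]-5,8-dimethoxy-4H-chromen-4-one
Product: 16 7-(benzyloxy)-2-[4-(benzyloxy)-3-methoxyphenyl]-3-hydroxy-5,8-dimethoxy-4H-chromen-4-one, via flavone epoxide 15 (not isolated)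
Conditions: dimethyldioxirane (0.07 M in acetone, 3 equiv), CH2Cl2, 0 °C → rt, 16 h; evaporate; p-TsOH·H2O (0.1 equiv), CH2Cl2, rt
Reagents that add atoms: dimethyldioxirane, CC1(C)OO1
Why: Neutral electrophilic epoxidation of the enol-ether-like C2=C3 bond gives racemic 15, which under acid catalysis opens to the C2 oxocarbenium ion and loses H-3, so both stereocentres vanish in the flavonol, and the aurone problem of direct alkaline peroxide oxidation of 6'-alkoxychalcones is avoided.

Step 11
Reactants: 16 3-hydroxyflavone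
Product: 17 7-(benzyloxy)-2-[4-(benzyloxy)-3-methoxyphenyl]-3,5,8-trimethoxy-4H-chromen-4-one
Conditions: MeI (2 equiv), K2CO3 (2 equiv), DMF, rt
Reagents that add atoms: iodomethane, CI
Why: Williamson ether synthesis on the only free hydroxyl, the acidic enolic 3-OH.

Step 12
Reactants: 17 7-(benzyloxy)-2-[4-(benzyloxy)-3-methoxyphenyl]-3,5,8-trimethoxy-4H-chromen-4-one
Product: 18 7-hydroxy-2-(4-hydroxy-3-methoxyphenyl)-3,5,8-trimethoxy-4H-chromen-4-one
Conditions: H2 (1 atm), 10% Pd/C, THF–MeOH 1:1, rt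
Reagents that add atoms: none
Why: Catalytic hydrogenolysis cleaves both aryl benzyl ethers, while the methyl ethers and the tetrasubstituted vinylogous-ester C2=C3 bond are inert at one atmosphere.

Step 13
Reactants: 18 7-hydroxy-2-(4-hydroxy-3-methoxyphenyl)-3,5,8-trimethoxy-4H-chromen-4-one
Product: 19 5,7-dihydroxy-2-(4-hydroxy-3-methoxyphenyl)-3,8-dimethoxy-4H-chromen-4-one
Conditions: AlCl3 (8 equiv), MeCN, 70 °C, 3 h; then 2 M aq HCl, 70 °C, 30 min
Reagents that add atoms: none
Why: Chelation-controlled Lewis acid demethylation in which aluminium forms a six-membered chelate between the C4 carbonyl and the peri 5-OMe and chloride removes that methyl group, while nitrile-tempered AlCl3 leaves the 3-, 8- and 3'-OMe groups intact.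

Step 14
Reactants: 19 5,7-dihydroxy-2-(4-hydroxy-3-methoxyphenyl)-3,8-dimethoxy-4H-chromen-4-one
Product: 20 2-[4-(acetyloxy)-3-methoxyphenyl]-3,8-dimethoxy-4-oxo-4H-chromene-5,7-diyl diacetate (triacetate)
Conditions: Ac2O (10 equiv), pyridine, DMAP (0.1 equiv), rt, 12 h
Reagents that add atoms: acetic anhydride, CC(=O)OC(C)=O
Why: Exhaustive O-acetylation under nucleophilic catalysis also acylates the chelated 5-OH, so all three phenols are masked alike.

Step 15
Reactants: 20 triacetate
Product: 21 5-acetoxy-2-(4-acetoxy-3-methoxyphenyl)-7-hydroxy-3,8-dimethoxy-4H-chromen-4-one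
Conditions: PhSH (1.5 equiv), imidazole (0.3 equiv), NMP, 0 °C → rt
Reagents that add atoms: none
Why: Chemoselective thiolysis (acyl transfer to thiolate) removes only the 7-acetate, because the 7-phenoxide, para to the C4 carbonyl, is the best leaving group of the three.

Step 16
Reactants: 21 5-acetoxy-2-(4-acetoxy-3-methoxyphenyl)-7-hydroxy-3,8-dimethoxy-4H-chromen-4-one
Product: 22 5-acetoxy-2-(4-acetoxy-3-methoxyphenyl)-3,8-dimethoxy-7-[(3-methylbut-2-en-1-yl)oxy]-4H-chromen-4-one
Conditions: prenyl bromide (1.3 equiv), K2CO3 (1.5 equiv), dry acetone, rt → 40 °C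
Reagents that add atoms: 1-bromo-3-methylbut-2-ene (prenyl bromide), CC(C)=CCBr
Why: Williamson ether synthesis (SN2 at the primary allylic carbon) on the only free phenol, under anhydrous carbonate conditions that aryl acetates tolerate.

Step 17
Reactants: 22 5-acetoxy-2-(4-acetoxy-3-methoxyphenyl)-3,8-dimethoxy-7-[(3-methylbut-2-en-1-yl)oxy]-4H-chromen-4-one
Product: 23 5,4'-dihydroxy-3,8,3'-trimethoxy-7-prenyloxyflavone
Conditions: K2CO3 (3 equiv), MeOH–THF 2:1, 0 °C → rt, 1 h; cold 0.5 M HCl to pH 6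
Reagents that add atoms: none
Why: Base-mediated transesterification (Zemplén-type methanolysis) removes both aryl acetates without acid, reductant or oxidant, so the acid-sensitive prenyl ether, the alkene and the methyl ethers are untouched and no stereocentre is involved.

## Compound list
1 | 2,4,6-trihydroxybenzaldehyde | O=Cc1c(O)cc(O)cc1O | starting material
2 | 2,6-dihydroxy-4-methoxybenzaldehyde | COc1cc(O)c(C=O)c(O)c1 | intermediate
3 | 2,6-bis(benzyloxy)-4-methoxybenzaldehyde | COc1cc(OCc2ccccc2)c(C=O)c(OCc2ccccc2)c1 | intermediate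
4 | 2,6-bis(benzyloxy)-4-methoxyphenyl formate (not isolated) | COc1cc(OCc2ccccc2)c(OC=O)c(OCc2ccccc2)c1 | intermediate
5 | 2,6-bis(benzyloxy)-4-methoxyphenol | COc1cc(OCc2ccccc2)c(O)c(OCc2ccccc2)c1 | intermediate
6 | 1,3-bis(benzyloxy)-2,5-dimethoxybenzene | COc1cc(OCc2ccccc2)c(OC)c(OCc2ccccc2)c1 | intermediate
7 | 1-[2,4-bis(benzyloxy)-3,6-dimethoxyphenyl]ethan-1-one | CC(=O)c1c(OC)cc(OCc2ccccc2)c(OC)c1OCc1ccccc1 | intermediate
8 | 1-[4-(benzyloxy)-2-hydroxy-3,6-dimethoxyphenyl]ethan-1-one | CC(=O)c1c(OC)cc(OCc2ccccc2)c(OC)c1O | intermediate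
9 | vanillin | COc1cc(C=O)ccc1O | starting material
10 | 4-(benzyloxy)-3-methoxybenzaldehyde | COc1cc(C=O)ccc1OCc1ccccc1 | intermediate
11 | 1-[4-(benzyloxy)-2-hydroxy-3,6-dimethoxyphenyl]-3-[4-(benzyloxy)-3-methoxyphenyl]-3-hydroxypropan-1-one (racemic, not isolated) | COc1cc(OCc2ccccc2)c(OC)c(O)c1C(=O)CC(O)c1ccc(OCc2ccccc2)c(OC)c1 | intermediate
12 | (E)-1-[4-(benzyloxy)-2-hydroxy-3,6-dimethoxyphenyl]-3-[4-(benzyloxy)-3-methoxyphenyl]prop-2-en-1-one | COc1cc(OCc2ccccc2)c(OC)c(O)c1C(=O)/C=C/c1ccc(OCc2ccccc2)c(OC)c1 | intermediate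
13 | 7-(benzyloxy)-2-[4-(benzyloxy)-3-methoxyphenyl]-5,8-dimethoxychroman-4-one (racemic, not isolated) | COc1cc(OCc2ccccc2)c(OC)c2OC(c3ccc(OCc4ccccc4)c(OC)c3)CC(=O)c12 | intermediate
14 | 7-(benzyloxy)-2-[4-(benzyloxy)-3-methoxyphenyl]-5,8-dimethoxy-4H-chromen-4-one | COc1cc(OCc2ccccc2)c(OC)c2oc(-c3ccc(OCc4ccccc4)c(OC)c3)cc(=O)c12 | intermediate
15 | 2,3-epoxide of 14 (racemic, cis-fused, not isolated) | COc1cc(OCc2ccccc2)c(OC)c2OC3(c4ccc(OCc5ccccc5)c(OC)c4)OC3C(=O)c12 | intermediate
16 | 7-(benzyloxy)-2-[4-(benzyloxy)-3-methoxyphenyl]-3-hydroxy-5,8-dimethoxy-4H-chromen-4-one | COc1cc(OCc2ccccc2)c(OC)c2oc(-c3ccc(OCc4ccccc4)c(OC)c3)c(O)c(=O)c12 | intermediate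
17 | 7-(benzyloxy)-2-[4-(benzyloxy)-3-methoxyphenyl]-3,5,8-trimethoxy-4H-chromen-4-one | COc1cc(OCc2ccccc2)c(OC)c2oc(-c3ccc(OCc4ccccc4)c(OC)c3)c(OC)c(=O)c12 | intermediate
18 | 7-hydroxy-2-(4-hydroxy-3-methoxyphenyl)-3,5,8-trimethoxy-4H-chromen-4-one | COc1cc(O)c(OC)c2oc(-c3ccc(O)c(OC)c3)c(OC)c(=O)c12 | intermediate
19 | 5,7-dihydroxy-2-(4-hydroxy-3-methoxyphenyl)-3,8-dimethoxy-4H-chromen-4-one | COc1cc(-c2oc3c(OC)c(O)cc(O)c3c(=O)c2OC)ccc1O | intermediate
20 | 2-[4-(acetyloxy)-3-methoxyphenyl]-3,8-dimethoxy-4-oxo-4H-chromene-5,7-diyl diacetate | COc1cc(-c2oc3c(OC)c(OC(C)=O)cc(OC(C)=O)c3c(=O)c2OC)ccc1OC(C)=O | intermediate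
21 | 5-acetoxy-2-(4-acetoxy-3-methoxyphenyl)-7-hydroxy-3,8-dimethoxy-4H-chromen-4-one | COc1cc(-c2oc3c(OC)c(O)cc(OC(C)=O)c3c(=O)c2OC)ccc1OC(C)=O | intermediate
22 | 5-acetoxy-2-(4-acetoxy-3-methoxyphenyl)-3,8-dimethoxy-7-[(3-methylbut-2-en-1-yl)oxy]-4H-chromen-4-one | COc1cc(-c2oc3c(OC)c(OCC=C(C)C)cc(OC(C)=O)c3c(=O)c2OC)ccc1OC(C)=O | intermediate
23 | 5,4'-dihydroxy-3,8,3'-trimethoxy-7-prenyloxyflavone (achiral) | COc1cc(-c2oc3c(OC)c(OCC=C(C)C)cc(O)c3c(=O)c2OC)ccc1O | target

## Step count and risks
Total step count: 17.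
Longest linear sequence: 16 (steps 1–6 and 8–17, from 1 to 23).

**Step 10.** Epoxidation of the C2=C3 bond is slow. It may lose out to oxidation of the benzylic C–H bonds or of the electron-rich rings.

The fallback sets out from 14 and comes back at 16. It replaces the electrophilic oxidant by metalation. C3–H is deprotonated with lithium diisopropylamide (LiN(iPr)2) in THF at −78 °C to give 7-(benzyloxy)-2-[4-(benzyloxy)-3-methoxyphenyl]-3-lithio-5,8-dimethoxy-4H-chromen-4-one F1. This is trapped with B(OMe)3 as dimethyl {7-(benzyloxy)-2-[4-(benzyloxy)-3-methoxyphenyl]-5,8-dimethoxy-4-oxo-4H-chromen-3-yl}boronate F2. The C–B bond is then oxidised in the same flask with H2O2/AcOH to give flavonol 16.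

**Step 13.** The two free phenols can anchor aluminium next to the 8-OMe and 3'-OMe groups, and the 3-OMe can also chelate. Over-demethylation is therefore the danger.

The fallback sets out from 18 and comes back at 20. Both phenols are capped first (Ac2O, pyridine, rt) to give 7,4'-diacetoxy-3,5,8,3'-tetramethoxyflavone F3. Only the peri 5-OMe is then cleaved with BCl3 (2.5 equiv, CH2Cl2, −78 → 0 °C) to give 7,4'-diacetoxy-5-hydroxy-3,8,3'-trimethoxyflavone F4. Acetylation of the 5-OH (Ac2O, pyridine, DMAP) gives triacetate 20.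

**Step 15.** The neighbouring 8-OMe may reduce the rate advantage of the 7-acetate, so the 4'-acetate could be lost as well.

The fallback sets out from 19 and comes back at 23. It uses no protecting groups. Triol 19 is treated with prenyl bromide (1.0 equiv) and KHCO3 (1.1 equiv) in DMF at rt → 40 °C.

Only the most acidic 7-OH is ionised. The 5-OH is chelated and the guaiacol-type 4'-OH is less acidic. The small amount of 7,4'-diether is removed by chromatography. This fallback passes through no new compound F0.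

## Further compounds
F1 | step 10 | 7-(benzyloxy)-2-[4-(benzyloxy)-3-methoxyphenyl]-3-lithio-5,8-dimethoxy-4H-chromen-4-one | COc1cc(OCc2ccccc2)c(OC)c2oc(-c3ccc(OCc4ccccc4)c(OC)c3)c([Li])c(=O)c12
F2 | step 10 | dimethyl {7-(benzyloxy)-2-[4-(benzyloxy)-3-methoxyphenyl]-5,8-dimethoxy-4-oxo-4H-chromen-3-yl}boronate | COB(OC)c1c(-c2ccc(OCc3ccccc3)c(OC)c2)oc2c(OC)c(OCc3ccccc3)cc(OC)c2c1=O
F3 | step 13 | 7,4'-diacetoxy-3,5,8,3'-tetramethoxyflavone | COc1cc(-c2oc3c(OC)c(OC(C)=O)cc(OC)c3c(=O)c2OC)ccc1OC(C)=O
F4 | step 13 | 7,4'-diacetoxy-5-hydroxy-3,8,3'-trimethoxyflavone | COc1cc(-c2oc3c(OC)c(OC(C)=O)cc(O)c3c(=O)c2OC)ccc1OC(C)=O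
F0 | step 15 | none | none
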